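**Plan**
- After removal of seven acetates, the methylcyclohexene (C1(Me)=C2H–C3H–C4H–C5H–C6H2) is cut at C3–C4 and C5–C6. This retro-[4+2] follows the presumed biosynthesis and gives a dehydroprenyl flavonol (diene 14) and a 2'-hydroxychalcone (dienophile 17).
- Enabling feature: the ring is a cyclohex-3-enyl aryl ketone, with the C1=C2 alkene γ,δ to the C4 ketone. The ortho-OH and C=O of its 2,4-dihydroxybenzoyl group close a temporary six-membered boron chelate that activates the enone and carries the chiral ligand.
- Diene 14 is cut at the ring B C3'–vinyl bond (Stille) and at pyranone ring C (Algar–Flynn–Oyamada), back to paeonol and 3-iodo-2,4-dimethoxybenzaldehyde. Dienophile 17 comes from paeonol and 2,4-dimethoxybenzaldehyde.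
- Forward order: the benzene rings are bought, ring C is closed (step 3), methyl ethers are exchanged for acetates, and the dienyl chain is joined (step 7). The cyclohexene is closed last (step 11) and the acetates are then removed (step 12).
- Stereochemistry: C4/C5 trans comes from the E-chalcone and C3/C4 trans from the exo transition state of the E-diene. The absolute sense (3R,4R,5S) comes from (S)-VANOL on boron.

Key step: step 11

Assumption: (S)-VANOL is taken to leave the Cα-Si/Cβ-Si face of the chelated chalcone open; if the sense of induction is the opposite one, (R)-VANOL is used and nothing else in the route changes.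

**Step 1**
Reactants: 1 2,4-dimethoxybenzaldehyde
Product: 5 3-iodo-2,4-dimethoxybenzaldehyde, via lithium amino alkoxide 2 (not isolated), via 3-lithio amino alkoxide 3 (not isolated), via 3-iodo amino alkoxide 4 (not isolated)
Conditions: 1-methylpiperazine, n-BuLi, THF, −20 °C, then 1; n-BuLi, −20 °C; I2, −78 °C → rt; H2O, aq Na2S2O3
Reagents that add atoms: iodine, II
Why: Lithium 4-methylpiperazin-1-ide masks the aldehyde in situ as an α-amino alkoxide that is a poor director, so directed ortho-metalation occurs at C3 between the two methoxy groups, and iodine quench followed by hydrolysis returns the aldehyde.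

**Step 2**
Reactants: 5 3-iodo-2,4-dimethoxybenzaldehyde; 6 paeonol (2-hydroxy-4-methoxyacetophenone)
Product: 7 (E)-2'-hydroxy-3-iodo-2,4,4'-trimethoxychalcone
Conditions: KOH (50% aq), EtOH, rt; then 1 M HCl
Reagents that add atoms: none
Why: In this Claisen–Schmidt condensation the enolate of 6 adds to the non-enolisable aldehyde and E1cB loss of water gives the thermodynamically preferred E-enone, while the aryl iodide and methyl ethers are inert to KOH.

**Step 3**
Reactants: 7 (E)-2'-hydroxy-3-iodo-2,4,4'-trimethoxychalcone
Product: 9 3-hydroxy-3'-iodo-7,2',4'-trimethoxyflavone, via trans-dihydroflavonol 8 (not isolated)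
Conditions: 30% H2O2, 5 M NaOH, MeOH, 0 °C → rt; then 1 M HCl
Reagents that add atoms: hydrogen peroxide, OO
Why: In the Algar–Flynn–Oyamada reaction, hydroperoxide attack on the enone and closure of ring C by the ring A phenoxide give dihydroflavonol 8, which a second equivalent of alkaline H2O2 dehydrogenates to the flavonol, the missing 6'-substituent on ring A favouring six- over five-membered closure.

**Step 4**
Reactants: 9 3-hydroxy-3'-iodo-7,2',4'-trimethoxyflavone
Product: 10 3,7,2',4'-tetrahydroxy-3'-iodoflavone
Conditions: BBr3 (excess), CH2Cl2, −78 °C → rt; MeOH, then H2O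
Reagents that add atoms: none
Why: BBr3 cleaves the three aryl methyl ethers by O-coordination and bromide attack on methyl, at a stage with no acid-sensitive alkene and with the iodide on an acceptor-substituted ring that resists protodeiodination.

**Step 5**
Reactants: 10 3,7,2',4'-tetrahydroxy-3'-iodoflavone
Product: 11 3,7,2',4'-tetraacetoxy-3'-iodoflavone
Conditions: Ac2O, pyridine, DMAP (cat.), rt
Reagents that add atoms: acetic anhydride, CC(=O)OC(C)=O
Why: Exhaustive DMAP-catalysed O-acylation installs groups that can be removed at the end without acid, and it caps the 3-OH/4-C=O pair so that it cannot bind boron in step 11.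

**Step 6**
Reactants: 12 2-methylbut-1-en-3-yne
Product: 13 (E)-tributyl(3-methylbuta-1,3-dien-1-yl)stannane
Conditions: Bu3SnH, Pd2(dba)3 (cat.), PCy3·HBF4 (cat.), i-Pr2NEt (cat.), CH2Cl2, 0 °C
Reagents that add atoms: tributyltin hydride, CCCC[SnH](CCCC)CCCC
Why: Palladium-catalysed hydrostannation is a syn addition to the alkyne that leaves the 1,1-disubstituted alkene alone, and the bulky PCy3 ligand steers tin to the terminal carbon, which gives the E-dienylstannane.

**Step 7**
Reactants: 11 3,7,2',4'-tetraacetoxy-3'-iodoflavone; 13 (E)-tributyl(3-methylbuta-1,3-dien-1-yl)stannane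
Product: 14 3,7,2',4'-tetraacetoxy-3'-[(E)-3-methylbuta-1,3-dienyl]flavone
Conditions: Pd2(dba)3 (cat.), AsPh3, CuI (cat.), DMF, 50 °C, BHT, dark
Reagents that add atoms: none
Why: The Stille coupling begins with oxidative addition of zerovalent palladium into the C–I bond and retains the alkene geometry, its base-free medium spares the four acetates, and AsPh3 and CuI speed transmetalation at the doubly ortho-substituted centre.

**Step 8**
Reactants: 1 2,4-dimethoxybenzaldehyde; 6 paeonol
Product: 15 (E)-2'-hydroxy-2,4,4'-trimethoxychalcone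
Conditions: KOH (50% aq), EtOH, rt; then 1 M HCl
Reagents that add atoms: none
Why: This is a Claisen–Schmidt condensation as in step 2, with the E geometry set by the E1cB dehydration.

**Step 9**
Reactants: 15 (E)-2'-hydroxy-2,4,4'-trimethoxychalcone
Product: 16 (E)-2,2',4,4'-tetrahydroxychalcone
Conditions: BBr3 (excess), CH2Cl2, −78 °C → rt; ice water, dark
Reagents that add atoms: none
Why: BBr3 ether cleavage is standard for methoxychalcones, boron binding at the 2'-O/C=O pair holds the open-chain E-enone during the reaction, and a cold, brief quench avoids ring closure through the new 2-OH.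

**Step 10**
Reactants: 16 (E)-2,2',4,4'-tetrahydroxychalcone
Product: 17 (E)-2,4,4'-triacetoxy-2'-hydroxychalcone
Conditions: Ac2O (3 equiv), pyridine, CH2Cl2, 0 °C
Reagents that add atoms: acetic anhydride, CC(=O)OC(C)=O
Why: Three equivalents of Ac2O acylate the three ordinary phenols, while the 2'-OH is held in a strong intramolecular hydrogen bond to the ketone, is the least nucleophilic, and stays free for boron.

**Step 11**
Reactants: 14 3,7,2',4'-tetraacetoxy-3'-[(E)-3-methylbuta-1,3-dienyl]flavone; 17 (E)-2,4,4'-triacetoxy-2'-hydroxychalcone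
Product: 20 (3R,4R,5S)-all-trans cycloadduct heptaacetate, via chalcone boron chelate 18 (not isolated), via cycloadduct boron chelate 19 (not isolated)
Conditions: 17, (S)-VANOL, B(OPh)3, 4 Å MS, CH2Cl2, rt, then 0.1 mmHg, 50 °C; 14, PhCF3, rt → 40 °C, dark; H2O work-up
Reagents that add atoms: none
Why: Exchange of the three phenoxides of B(OPh)3 for the VANOL diolate and the ortho-phenol of 17 gives the tetracoordinate chelate 18, in which the ketone oxygen is bound to boron in a temporary six-membered ring and the enone LUMO is lowered, so that a concerted, asynchronous, suprafacial [4+2] cycloaddition with the s-cis diene of 14 can run near room temperature (bond C5–C6 leading, bond C3–C4 lagging) and water then frees 20 from 19. The closest known reaction type is the biomimetic Diels–Alder reaction of 2'-hydroxychalcones with dehydroprenylarenes promoted by chiral diol–boron complexes. The cyclohexene is closed intermolecularly as a 4+2 union of the four diene carbons (C3, C2, C1, C6) with Cα and Cβ of the chalcone (C4, C5), both σ bonds being made in one event. C4 and C5 come out trans because the E geometry of 17 is carried over suprafacially, C3 comes out trans to C4 because the E-diene reacts through the exo transition state (aroyl–boron unit turned away from the diene, resorcinyl ring of 17 under it), and the absolute sense follows from attack on the Cα-Si/Cβ-Si face left open by the (S)-VANOL vault. Regioselectivity (aroyl next to the flavonol-bearing carbon, methyl para to it) is secured by the matched 1-aryl and 3-methyl groups, which place the largest HOMO coefficient on the CH2 terminus that attacks Cβ. Exo selectivity is the demanding point and rests on the two ortho-acetoxy groups, which twist ring B out of the diene plane and clash with the bulky boron–VANOL–aroyl unit in the endo arrangement, while chemoselectivity rests on 17 holding the only free chelating OH/C=O pair and on boron in 18 having no open site for the carbonyl groups of 14.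

**Step 12**
Reactants: 20 (3R,4R,5S)-all-trans cycloadduct heptaacetate
Product: 21 CNP0190989.1
Conditions: K2CO3, degassed MeOH/THF, Ar, 0 °C → rt; then 1 M HCl to pH 5, 0 °C
Reagents that add atoms: none
Why: Base-catalysed methanolysis removes all seven aryl and enol acetates, enolisation at C4 cannot erode configuration because the all-trans, all-equatorial isomer is the favoured epimer, and avoiding strong acid and oxygen protects the trisubstituted alkene and the flavonol.

**Compound list**
1 | 2,4-dimethoxybenzaldehyde | COc1ccc(C=O)c(OC)c1 | starting material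
2 | lithium (2,4-dimethoxyphenyl)(4-methylpiperazin-1-yl)methanolate, racemic | COc1ccc(C(O[Li])N2CCN(C)CC2)c(OC)c1 | intermediate
3 | 3-lithio derivative of 2, racemic | COc1ccc(C(O[Li])N2CCN(C)CC2)c(OC)c1[Li] | intermediate
4 | 3-iodo derivative of 2, racemic | COc1ccc(C(O[Li])N2CCN(C)CC2)c(OC)c1I | intermediate
5 | 3-iodo-2,4-dimethoxybenzaldehyde | COc1ccc(C=O)c(OC)c1I | intermediate
6 | paeonol, 1-(2-hydroxy-4-methoxyphenyl)ethanone | CC(=O)c1ccc(OC)cc1O | starting material
7 | (E)-1-(2-hydroxy-4-methoxyphenyl)-3-(3-iodo-2,4-dimethoxyphenyl)prop-2-en-1-one | COc1ccc(C(=O)/C=C/c2ccc(OC)c(I)c2OC)c(O)c1 | intermediate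
8 | trans-3-hydroxy-2-(3-iodo-2,4-dimethoxyphenyl)-7-methoxychroman-4-one, racemic | COc1ccc2C(=O)C(O)C(c3ccc(OC)c(I)c3OC)Oc2c1 | intermediate
9 | 3-hydroxy-2-(3-iodo-2,4-dimethoxyphenyl)-7-methoxychromen-4-one | COc1ccc2c(=O)c(O)c(-c3ccc(OC)c(I)c3OC)oc2c1 | intermediate
10 | 2-(2,4-dihydroxy-3-iodophenyl)-3,7-dihydroxychromen-4-one | Oc1ccc2c(=O)c(O)c(-c3ccc(O)c(I)c3O)oc2c1 | intermediate
11 | 2-(2,4-diacetoxy-3-iodophenyl)-4-oxochromene-3,7-diyl diacetate | CC(=O)Oc1ccc2c(=O)c(OC(C)=O)c(-c3ccc(OC(C)=O)c(I)c3OC(C)=O)oc2c1 | intermediate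
12 | 2-methylbut-1-en-3-yne | C=C(C)C#C | starting material
13 | (E)-tributyl(3-methylbuta-1,3-dien-1-yl)stannane | CCCC[Sn](CCCC)(CCCC)/C=C/C(C)=C | intermediate
14 | 2-{2,4-diacetoxy-3-[(E)-3-methylbuta-1,3-dienyl]phenyl}-4-oxochromene-3,7-diyl diacetate | CC(=O)Oc1ccc2c(=O)c(OC(C)=O)c(-c3ccc(OC(C)=O)c(/C=C/C(C)=C)c3OC(C)=O)oc2c1 | intermediate
15 | (E)-3-(2,4-dimethoxyphenyl)-1-(2-hydroxy-4-methoxyphenyl)prop-2-en-1-one | COc1ccc(C(=O)/C=C/c2ccc(OC)cc2OC)c(O)c1 | intermediate
16 | (E)-1,3-bis(2,4-dihydroxyphenyl)prop-2-en-1-one | Oc1ccc(C(=O)/C=C/c2ccc(O)cc2O)c(O)c1 | intermediate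
17 | (E)-1-(4-acetoxy-2-hydroxyphenyl)-3-(2,4-diacetoxyphenyl)prop-2-en-1-one | CC(=O)Oc1ccc(C(=O)/C=C/c2ccc(OC(C)=O)cc2OC(C)=O)c(O)c1 | intermediate
18 | spiro boron chelate of 17 (2'-O and C=O on boron) with the (S)-VANOL diolate; the S axis is not expressible in SMILES | CC(=O)Oc1ccc2c(c1)O[B-]1(Oc3c(c(-c4ccccc4)cc4ccccc34)-c3c(O1)c4ccccc4cc3-c3ccccc3)[O+]=C2/C=C/c1ccc(OC(C)=O)cc1OC(C)=O | intermediate
19 | (S)-VANOL boron chelate of cycloadduct 20, (3R,4R,5S); the S axis is not expressible in SMILES | CC1=C[C@@H](c2c(OC(C)=O)ccc(-c3oc4cc(OC(C)=O)ccc4c(=O)c3OC(C)=O)c2OC(C)=O)[C@H](C2=[O+][B-]3(Oc4c(c(-c5ccccc5)cc5ccccc45)-c4c(O3)c5ccccc5cc4-c4ccccc4)Oc3cc(OC(C)=O)ccc23)[C@@H](c2ccc(OC(C)=O)cc2OC(C)=O)C1 | intermediate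
20 | all-trans heptaacetate, (3R,4R,5S): C3 carries 2,6-diacetoxy-3-(3,7-diacetoxy-4-oxochromen-2-yl)phenyl, C4 carries 4-acetoxy-2-hydroxybenzoyl, C5 carries 2,4-diacetoxyphenyl | CC1=C[C@@H](c2c(OC(C)=O)ccc(-c3oc4cc(OC(C)=O)ccc4c(=O)c3OC(C)=O)c2OC(C)=O)[C@H](C(=O)c2ccc(OC(C)=O)cc2O)[C@@H](c2ccc(OC(C)=O)cc2OC(C)=O)C1 | intermediate
21 | CNP0190989.1, 2-{3-[(1R,5S,6R)-6-(2,4-dihydroxybenzoyl)-5-(2,4-dihydroxyphenyl)-3-methylcyclohex-2-en-1-yl]-2,4-dihydroxyphenyl}-3,7-dihydroxychromen-4-one | CC1=C[C@@H](c2c(O)ccc(-c3oc4cc(O)ccc4c(=O)c3O)c2O)[C@H](C(=O)c2ccc(O)cc2O)[C@@H](c2ccc(O)cc2O)C1 | target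

**Total step count:** 12.
**Longest linear sequence:** 8 steps (steps 1, 2, 3, 4, 5, 7, 11, 12).

**Steps most likely to fail**

**Step 11.**
- What may go wrong: insufficient preference for the exo over the endo transition state, or incomplete facial discrimination. The electron-poor, hindered diene may also react slowly and polymerise in competition.
- The fallback replaces Lewis acid control by biocatalysis. It sets out from 14 and 16 and comes back to the route at 21.
- Compound 14 is deacetylated briefly (K2CO3, degassed MeOH, 0 °C, aq NH4Cl quench) to the free dehydroprenyl flavonol F1.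
- F1 is used at once with unprotected chalcone 16 in Tris-HCl buffer (pH 8, DMSO co-solvent, 30 °C). The catalyst is a recombinant exo-selective FAD-dependent Diels–Alderase of Morus alba (MaDA-3).
- The enzyme pocket, instead of the boron ligand, should fix the exo orientation and the face. No protecting group is left to remove.

**Step 7.**
- What may go wrong: slow transmetalation at the doubly ortho-substituted arylpalladium iodide, which allows protodestannylation and homocoupling of the stannane. Long heating may also cause loss of acetates or polymerisation of the diene.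
- The fallback builds the C5 chain as an alcohol and makes the diene by elimination. It sets out from 11 and comes back at 14.
- A Mizoroki–Heck reaction of 11 with 2-methylbut-3-en-2-ol (Pd(OAc)2, Bu4NCl, NaHCO3, DMF, 70 °C) should give the E-configured tertiary allylic alcohol F2.
- Acid-catalysed dehydration of F2 (p-TsOH cat., toluene, 60 °C, 4 Å MS) through the aryl-stabilised allyl cation should give 14.

**Step 3.**
- What may go wrong: the oxidation may stall at the dihydroflavonol stage, five-membered ring closure may compete, or alkaline peroxide may cleave the chalcone by retro-aldol. All three are made more likely by the twisted, ortho-disubstituted ring B.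
- The fallback separates ring closure from C3 oxygenation. It sets out from 7 and comes back at 9.
- Oxidative cyclisation of 7 (I2 cat., DMSO, 125 °C) gives the flavone F3.
- F3 is deprotonated at C3 with LiN(i-Pr)2 (THF, −78 °C) and trapped with B(OMe)3 as the dimethyl flavon-3-ylboronate F4.
- Oxidation of F4 with H2O2/AcOH gives 9.

**Further compounds**
F1 | step 11 | 2-{2,4-dihydroxy-3-[(E)-3-methylbuta-1,3-dienyl]phenyl}-3,7-dihydroxychromen-4-one | Oc1ccc2c(=O)c(O)c(-c3ccc(O)c(/C=C/C(C)=C)c3O)oc2c1
F2 | step 7 | 2-{2,4-diacetoxy-3-[(E)-3-hydroxy-3-methylbut-1-enyl]phenyl}-4-oxochromene-3,7-diyl diacetate | CC(=O)Oc1ccc2c(=O)c(OC(C)=O)c(-c3ccc(OC(C)=O)c(/C=C/C(C)(C)O)c3OC(C)=O)oc2c1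
F3 | step 3 | 2-(3-iodo-2,4-dimethoxyphenyl)-7-methoxychromen-4-one | COc1ccc2c(=O)cc(-c3ccc(OC)c(I)c3OC)oc2c1
F4 | step 3 | dimethyl [2-(3-iodo-2,4-dimethoxyphenyl)-7-methoxy-4-oxochromen-3-yl]boronate | COc1ccc2c(=O)c(B(OC)OC)c(-c3ccc(OC)c(I)c3OC)oc2c1
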